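The numbers were chosen freely.

The question is how the electrophile that escapes the protic impurity divides between target and self-condensation product, and which recipe tips that division towards target.

| setting | delta | alpha | zeta | theta | gamma |
|---|---|---|---|---|---|
| electrophile | 24 mM | 24 mM | 24 mM | 24 mM | 24 mM |
| nucleophile | 60.0 mM | 60.0 mM (fed, over 2.0 min) | 60.0 mM | 60.0 mM (fed, over 20 min) | 60.0 mM |
| free base | 48.0 mM (fed, over 20 min) | 48.0 mM | 48.0 mM | 48.0 mM | 48.0 mM |
| protic impurity | 24.0 mM | 24.0 mM | 24.0 mM | 24.0 mM | 24.0 mM |
| temperature | 50 °C | 50 °C | 50 °C |  |  |
| time | 25 min | 25 min | 25 min | 25 min | 25 min |
| remark | all else is in the flask from the start; the feed brings no volume worth counting | all else is in the flask from the start; the feed brings no volume worth counting | everything together at the start | the addition at 20 °C, then warmed to 50 °C; the feed brings no volume worth counting | everything together at the start at 20 °C, warmed to 50 °C at 20 min |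

1. the flask that comes out highest in share of target in target plus self-condensation product, or "all alike" when all lie within 1.5 percentage points (delta / alpha / zeta / theta / gamma / all alike)
2. share of target in target plus self-condensation product at the end, delta
3. share of target in target plus self-condensation product at the end, alpha
4. share of target in target plus self-condensation product at the end, zeta
5. share of target in target plus self-condensation product at the end, theta
6. share of target in target plus self-condensation product at the end, gamma

- a species is counted by the electrophile in it: one self-condensation product counts as two
- amounts and yields of acid set free count idle adduct too
- for a step with 2 of a species take k times the square, and two of it per event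
- all constants are for 50 °C and move with temperature by the activation energies and enthalpies

    2 electrophile → self-condensation product (k1 = 0.010 M⁻¹ s⁻¹, Ea1 = 79.0 kJ mol⁻¹)
    electrophile + acid set free ⇌ idle adduct, settled at all times (K2 = 86 M⁻¹, ΔH2 = −27.0 kJ mol⁻¹)
    acid set free + free base ⇌ salt of the base (K3 = 21000 M⁻¹, k3 = 0.64 M⁻¹ s⁻¹, Ea3 = 45.0 kJ mol⁻¹, ΔH3 = 18.0 kJ mol⁻¹)
    nucleophile + acid set free ⇌ protonated nucleophile, settled at all times (K4 = 1200 M⁻¹, ΔH4 = 11.0 kJ mol⁻¹)
    electrophile + protic impurity → quenched substrate (k5 = 0.79 M⁻¹ s⁻¹, Ea5 = 56.0 kJ mol⁻¹)
    electrophile + nucleophile → acid set free + target (k6 = 0.023 M⁻¹ s⁻¹, Ea6 = 52.0 kJ mol⁻¹)
    (constants at 50 °C)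

We climb the time scales from the fastest, and our reckoning starts with the acid set free. It balances at once and sits on the nucleophile rather than on the electrophile, since binding constant times charge gives 72.0 for the first and 2.06 for the second. Free acid then meets free base with a forward half-life of 0.376 min, as charged. The next rung is the quench: the protic impurity, as charged, gives the electrophile a half-life of 0.609 min at 50 °C. The target step, pseudo-first-order in the charged nucleophile, has a half-life of 8.37 min, and the first half-life of self-condensation is 34.7 min, against a run of 25 min. The quench outruns the target step by a factor of 13.7, so we expect the end state to hold mostly quenched substrate, with target and self-condensation product as two small side channels.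

With the nucleophile in from the start, how fast the quench runs should then matter little to their ratio. Let λ be the first-order rate of the quench. Target collects in proportion to the electrophile summed over time, which is its charge over λ. Self-condensation takes two electrophile per event from the square of the electrophile, whose sum is half the charge squared over λ. The two and the half cancel, and so does λ, which leaves the selectivity factor σ = 5.75: target gained per electrophile lost to self-condensation, the target constant times nucleophile over the self-condensation constant times starting electrophile. The share is σ over one plus σ, or 85.2% for zeta, and delta, with the same nucleophile in from the start, should stand beside it. This is rough, since the impurity charge equals the electrophile charge and the clock slows as both fall.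

At 20 °C the activation energies raise σ by a factor of 2.80 to 16.1. The quench half-life there is 5.14 min, shorter than the cold stretch of gamma, which lasts 20.0 min, so we give gamma 94.1%. Alpha should fall below zeta, since its feed of 2.0 min outlasts the quench half-life and the early electrophile meets little nucleophile. Theta should fall below gamma for the same reason, its feed of 20 min outlasting the cold half-life.

The forecast, above our zeta figure and level with our gamma figure, named gamma with 87.2% for delta, 84% for alpha, 87.6% for zeta, 91% for theta and 94% for gamma, pointing to “the cold start, which slows self-condensation (highest activation energy) more than the target step”.

The simulation gives 88.1% for delta, 83.6% for alpha, 88.1% for zeta, 89.9% for theta and 94.2% for gamma, so gamma comes out highest.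

Carried to gamma, σ gave 94.1% against the 94.2% of the run, and for zeta it gave 85.2% against 88.1%. The quench itself widens the gap between gamma and alpha: the same comparison with that step taken away shows 5 percentage points, against 11 points with it. In the neighbour of gamma charged with 24 mM of nucleophile, the cold σ scales down to 6.43, which gives a share of 86.5%, and that flask reads 85.9%.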